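**Retrosynthetic overview**
1. Both benzene rings are bought intact and no ring is formed. Ring A comes from divarinol 1. Ring B is atraric acid 2, used unprotected.
2. Ring A, C–CHO disconnection (made first): the future acyl carbon is put on 1 as a formyl group by Vilsmeier–Haack reaction (iminium salt 3, then aldehyde 4).
3. Ring A, O–CH3 disconnection (made second): site-selective 4-O-methylation of 4 gives aldehyde 5.
4. Key disconnection (made last): the depside acyl C–O bond. It is formed directly from aldehyde 5 and the 4-OH of 2 by oxidative carbene catalysis through acyl triazolium 6. This gives peruvinide A 7 without a free acid, an activating agent or a protecting group.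

Assumption: the SMILES holds no stereocentre, stereogenic axis or configured double bond, so 7 is achiral and no stereocontrol step is needed.

**Step 1**
Reactants: 1 divarinol (5-propylbenzene-1,3-diol)
Product: 4 2,4-dihydroxy-6-propylbenzaldehyde, via aryl iminium chloride 3 (not isolated)
Conditions: POCl3 (1.3 equiv), DMF, 0 °C to rt, 3 h; then ice-water, rt, filter or extract
Reagents that add atoms: N,N-dimethylformamide CN(C)C=O; water O
Why: Vilsmeier–Haack formylation: the chloroiminium ion attacks the doubly activated C4/C6 position (equivalent by symmetry, para to one OH and ortho to the other) rather than the crowded C2 between both OH groups, and water hydrolyses 3 to the aldehyde; no stereocentre is formed.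

**Step 2**
Reactants: 4 2,4-dihydroxy-6-propylbenzaldehyde
Product: 5 2-hydroxy-4-methoxy-6-propylbenzaldehyde
Conditions: MeI (1.05 equiv), K2CO3 (1.0 equiv), acetone, rt, 16 h
Reagents that add atoms: iodomethane CI
Why: Williamson ether synthesis under stoichiometric control: the 2-OH is held in a strong hydrogen bond to the formyl group and is poorly nucleophilic, so one equivalent of base and MeI alkylates only the para 4-OH; no stereocentre is formed.

**Step 3**
Reactants: 5 2-hydroxy-4-methoxy-6-propylbenzaldehyde; 2 atraric acid (methyl 2,4-dihydroxy-3,6-dimethylbenzoate, 1.1 equiv)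
Product: 7 peruvinide A (3-hydroxy-4-(methoxycarbonyl)-2,5-dimethylphenyl 2-hydroxy-4-methoxy-6-propylbenzoate), via acyl triazolium iodide 6 (not isolated)
Conditions: 1,4-dimethyl-4H-1,2,4-triazol-1-ium iodide (10 mol%), 1,8-diazabicyclo[5.4.0]undec-7-ene (DBU, 30 mol%), 3,3',5,5'-tetra-tert-butyl-4,4'-diphenoquinone (1.05 equiv), 4 Å molecular sieves, THF, N2, rt to 40 °C, 24 h; then 0.5 M citric acid wash
Reagents that add atoms: none
Why: Proposed new method: direct aldehyde-to-depside oxidative esterification by N-heterocyclic carbene catalysis on an unprotected, di-ortho-substituted salicylaldehyde and an unprotected resorcylate, a substrate pairing on which this reactivity has not been shown; the very small 1,4-dimethyl-1,2,4-triazol-5-ylidene adds to the hydrogen-bond-activated C=O of 5 (substoichiometric DBU keeps most of 5 un-ionised), two-electron oxidation by the diphenoquinone gives acyl triazolium 6, and the free 4-OH of 2 attacks 6 with the ortho-phenol(ate) of ring A acting as intramolecular general base (as in salicylate ester solvolysis), which forms the acyl C–O bond and releases the carbene; the 2-OH groups of 2 and 5 are chelated to their own carbonyl groups and flanked on both sides, and the reduced oxidant is too hindered to be acylated, so only the 4-O-ester forms; the closest known reaction type is carbene-catalysed oxidative esterification of simple aromatic aldehydes with alcohols using the same quinone oxidant; no stereocentre is formed.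

**Compound list**
1 | divarinol (5-propylbenzene-1,3-diol) | CCCc1cc(O)cc(O)c1 | starting material
2 | atraric acid (methyl 2,4-dihydroxy-3,6-dimethylbenzoate) | COC(=O)c1c(C)cc(O)c(C)c1O | starting material
3 | N-[(2,4-dihydroxy-6-propylphenyl)methylidene]-N-methylmethanaminium chloride (not isolated) | CCCc1cc(O)cc(O)c1C=[N+](C)C.[Cl-] | intermediate
4 | 2,4-dihydroxy-6-propylbenzaldehyde | CCCc1cc(O)cc(O)c1C=O | intermediate
5 | 2-hydroxy-4-methoxy-6-propylbenzaldehyde | CCCc1cc(OC)cc(O)c1C=O | intermediate
6 | 5-(2-hydroxy-4-methoxy-6-propylbenzoyl)-1,4-dimethyl-4H-1,2,4-triazol-1-ium iodide (catalyst-bound, not isolated) | CCCc1cc(OC)cc(O)c1C(=O)c1n(C)cn[n+]1C.[I-] | intermediate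
7 | peruvinide A, 3-hydroxy-4-(methoxycarbonyl)-2,5-dimethylphenyl 2-hydroxy-4-methoxy-6-propylbenzoate (achiral) | CCCc1cc(OC)cc(O)c1C(=O)Oc1cc(C)c(C(=O)OC)c(O)c1C | target

**Total step count:** 3. **Longest linear sequence:** 3 (1 to 4 to 5 to 7; 2 enters in the last step).

**Steps most likely to fail, most risky first**

The greatest risk is the new oxidative depside coupling, step 3.
- Carbene addition to a hindered, electron-rich aldehyde may be slow.
- Ionised 5 is a poor electrophile.
- 6 could acylate the 2-OH of another molecule of 5, or be hydrolysed by traces of water.

The fallback uses known chemistry only. It sets out from 5 and comes back to the route at 7, at the cost of one extra step. Pinnick–Lindgren oxidation of 5 (NaClO2, NaH2PO4, sulfamic acid as hypochlorite scavenger, aqueous dioxane, 0 °C) gives 2-hydroxy-4-methoxy-6-propylbenzoic acid F1. F1 is then condensed with the 4-OH of 2 by the classical depside method (N,N'-dicyclohexylcarbodiimide, dry toluene, rt) to give 7.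

The second risk is the mono-methylation, step 2, which can give some 2,4-dimethyl ether or stop short. The fallback replaces kinetic selection by chelation-controlled deprotection. It sets out from 4 and comes back at 5. Exhaustive methylation (excess MeI, K2CO3, DMF, 50 °C) gives 2,4-dimethoxy-6-propylbenzaldehyde F2. BCl3 (1.1 equiv, CH2Cl2, −78 to 0 °C) binds the formyl oxygen and cleaves only the ortho methoxy group, which gives 5.

The third risk is the formylation, step 1, which may give some 2,6-dihydroxy-4-propyl isomer, diformylation, or O-formylated or O-phosphorylated material. The fallback inverts the order of events and uses phenoxide-directed formylation. It sets out from 1 and comes back at 5, so it bypasses 4. Mono-O-methylation of 1 (MeI 1.0 equiv, K2CO3, acetone, unreacted 1 recycled) gives 3-methoxy-5-propylphenol F3. Casnati–Skattebøl formylation (MgCl2, Et3N, paraformaldehyde, MeCN, reflux) delivers the formyl group only ortho to the magnesium phenoxide. Of the two ortho sites, it prefers the one para to the methoxy group, which gives 5.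

**Further compounds**
F1 | step 3 | 2-hydroxy-4-methoxy-6-propylbenzoic acid (divaricatinic acid) | CCCc1cc(OC)cc(O)c1C(=O)O
F2 | step 2 | 2,4-dimethoxy-6-propylbenzaldehyde | CCCc1cc(OC)cc(OC)c1C=O
F3 | step 1 | 3-methoxy-5-propylphenol | CCCc1cc(O)cc(OC)c1
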